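Atoms carry their positions in the target SMILES. The route rests on cutting the C7–C15 bond: quaternary C7 is at once the α-carbon of lactam carbonyl C8, the substituent on enone β-carbon C15 and the bridgehead shared by rings C and D. In one operation the C7 lactam enolate is joined to the β-triflyloxy enone carbon C15 under zerovalent palladium, which closes ring C, sets C7 and completes the 3-azabicyclo[3.3.1]nonan-2-one core with the ring B enone in place. The precursor is a 1-azabicyclo[5.2.2]undecane lactam (ring D bridged by the nine-membered ring) whose C12 arm ends in a 2-alkyl-3-triflyloxycyclohexenone and whose C7 carries the 2-(methoxycarbonyl)allyl group.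

Key step: step 19

Remarks on the chemistry (Ar = 2,6-dimethoxyphenyl, Ts = 4-toluenesulfonyl, TBS = tert-butyldimethylsilyl):
- N10 lies between C8 and C11 and is bonded to neither bridgehead of the C/D bicycle, so that core is a 3-azabicyclo[3.3.1]nonane (bridgeheads C7 and C12, one-atom bridge C22). C14 and C15 both end up inside ring C, so the closure is endo with respect to C14=C15.
- In the triflate the ring B protons at C19 and C16 are more acidic than lactam C7–H. The ketone is therefore masked in the flask as its potassium enolate by the first equivalent of base; this shuts the addition–elimination channel, so the closure is committed to palladium catalysis.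
- Assumption: the Et-DuPhos antipode used in step 2 is the one that gives the (S)-acid.
- Assumption: C32 keeps the configuration of 11 through steps 7–10 and 25, which avoid strongly enolising conditions.
- Compounds 27–29 are drawn as one C7 epimer; the mixture is carried on because step 19 planarises C7.

Step 1
Reactants: 1 2,6-dimethoxybenzaldehyde; 2 dimethyl succinate
Product: 3 (E)-benzylidenesuccinic half-ester
Conditions: NaOMe, MeOH, reflux; then aq. HCl
Reagents that add atoms: none
Why: Stobbe condensation, in which the succinate enolate adds to the aldehyde, the alkoxide lactonises to a paraconic ester and base-induced ring opening gives the (E)-alkylidene half-ester with the free acid on the CH2 arm.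

Step 2
Reactants: 3 (E)-benzylidenesuccinic half-ester
Product: 4 (S)-benzylsuccinic half-ester
Conditions: H2 (5 bar), [Rh(cod)(Et-DuPhos)]BF4 (1 mol %), MeOH, 25 °C
Reagents that add atoms: none
Why: Rhodium-catalysed asymmetric hydrogenation of an itaconate-type half-ester, a standard substrate class for bisphospholane ligands, should set C12 as (S) under catalyst control.

Step 3
Reactants: 4 (S)-benzylsuccinic half-ester
Product: 5 (S)-β-(2,6-dimethoxybenzyl)-γ-butyrolactone
Conditions: LiBH4, THF, 0 → 50 °C; then 2 M HCl, 25 °C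
Reagents that add atoms: none
Why: Chemoselective half-ester reduction and lactonisation, since LiBH4 reduces the methyl ester but not the lithium carboxylate, so that C11 becomes the ring OCH2 and C23 the lactone carbonyl.

Step 4
Reactants: 5 (S)-β-(2,6-dimethoxybenzyl)-γ-butyrolactone
Product: 7 (S)-α-methylene-β-(2,6-dimethoxybenzyl)-γ-butyrolactone, via formyl lactone enolate 6 (not isolated)
Conditions: NaH, HCO2Et, THF, 0 → 25 °C; then (CH2O)n, THF, 65 °C
Reagents that add atoms: formaldehyde (used as paraformaldehyde), C=O
Why: α-Methylenation of a lactone through its α-formyl sodium salt (Claisen formylation, aldol addition to formaldehyde and loss of formate) installs C28 as the exocyclic methylene on C22.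

Step 5
Reactants: 7 (S)-α-methylene-β-(2,6-dimethoxybenzyl)-γ-butyrolactone; 8 tert-butyl 4-chloro-3-oxobutanoate
Product: 10 spiro lactone–cyclopentanone tert-butyl β-keto ester, via Michael adduct 9 (not isolated)
Conditions: Cs2CO3 (10 mol %), MeCN, 25 °C; evaporate; then LiN(SiMe3)2 (2.3 equiv), THF, −78 → 0 °C
Reagents that add atoms: none
Why: Michael-initiated ring closure, in which the β-keto ester adds to the α-methylene lactone (C28–C29) and the dianion then closes by 5-exo-tet alkylation of the C22 lactone enolate on the α-chloro ketone carbon C7 from the face anti to the C12 benzyl group, which should set quaternary C22 and place ketone C8 and ester-bearing C29 regiospecifically.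

Step 6
Reactants: 11 (R)-3-amino-2-methylpropanoic acid; 12 Fmoc-OSu
Product: 13 (R)-3-(Fmoc-amino)-2-methylpropanoic acid
Conditions: NaHCO3, acetone–H2O, 25 °C; then aq. HCl
Reagents that add atoms: none
Why: Carbamate formation from the amine and the succinimidyl carbonate (Schotten–Baumann type) leaves C32 untouched.

Step 7
Reactants: 13 (R)-3-(Fmoc-amino)-2-methylpropanoic acid; 10 spiro lactone–cyclopentanone tert-butyl β-keto ester
Product: 15 C29-acylated tricarbonyl, via acid chloride 14 (not isolated)
Conditions: 13, (COCl)2, DMF (cat.), CH2Cl2, 0 → 25 °C, evaporate; then 10, MgCl2, pyridine, CH2Cl2, 25 °C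
Reagents that add atoms: none
Why: C-Acylation of a cyclic β-keto ester through its magnesium enolate (soft enolisation with MgCl2 and pyridine) joins C29 to C30, and the weak base should not epimerise C32 through a ketene.

Step 8
Reactants: 15 C29-acylated tricarbonyl
Product: 17 nine-membered lactam β-keto ester, via free amine 16 (not isolated)
Conditions: DBU (2 equiv), CH2Cl2, 25 °C
Reagents that add atoms: none
Why: Successive ring expansion, in which E1cB loss of the Fmoc group frees N10, N10 adds to ring ketone C8 through a six-membered cyclol, and retro-Claisen cleavage of C8–C29 to the stabilised β-keto ester enolate enlarges the five-membered ring by four atoms.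

Step 9
Reactants: 17 nine-membered lactam β-keto ester
Product: 19 nine-membered keto lactam, via keto acid 18 (not isolated)
Conditions: CF3CO2H–CH2Cl2 (1:4), 25 °C; then toluene, 60 °C
Reagents that add atoms: none
Why: Acidolysis of the tert-butyl ester and decarboxylation of the β-keto acid leave C29 as CH2 without base, which should spare C32.

Step 10
Reactants: 19 nine-membered keto lactam
Product: 20 dioxolane ketal
Conditions: (Me3SiOCH2)2, Me3SiOTf (5 mol %), CH2Cl2, −78 → −20 °C; then pyridine
Reagents that add atoms: 1,2-bis(trimethylsilyloxy)ethane, C[Si](C)(C)OCCO[Si](C)(C)C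
Why: Silyl-triflate-catalysed ketalisation with the bis-silyl ether of ethylene glycol masks the C30 ketone at low temperature through the oxocarbenium ion and not through the enol towards C32.

Step 11
Reactants: 20 dioxolane ketal
Product: 21 diol
Conditions: LiBH4, THF–MeOH, 0 → 25 °C; then H2O
Reagents that add atoms: none
Why: Chemoselective ester reduction, since LiBH4 opens the lactone to the 1,4-diol (C23 and C11 alcohols) and leaves the secondary lactam and the ketal alone.

Step 12
Reactants: 21 diol
Product: 22 bis-tosylate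
Conditions: TsCl (3 equiv), Et3N, Me3N·HCl (10 mol %), CH2Cl2, 0 °C
Reagents that add atoms: 4-toluenesulfonyl chloride (TsCl), Cc1ccc(cc1)S(Cl)(=O)=O
Why: Amine-catalysed sulfonylation converts both primary alcohols fast enough to outrun tetrahydrofuran formation from a monotosylate, and needs no selectivity because only the C11 tosylate can later be displaced (C23 is neopentyl).

Step 13
Reactants: 22 bis-tosylate
Product: 23 bicyclic lactam C23 tosylate
Conditions: NaH, NaI (20 mol %), DMF, 0 → 25 °C
Reagents that add atoms: none
Why: Intramolecular N-alkylation of the lactam anion (6-exo-tet at C11, helped by Finkelstein exchange that the neopentyl C23 tosylate cannot undergo) closes ring D and gives the 1-azabicyclo[5.2.2]undecane lactam.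

Step 14
Reactants: 23 bicyclic lactam C23 tosylate
Product: 24 bicyclic lactam diene alcohol
Conditions: Li, NH3(l), THF, t-BuOH, −78 °C; then NH4Cl
Reagents that add atoms: none
Why: Birch reduction turns the 2-alkyl-1,3-dimethoxybenzene into the 1,5-dimethoxycyclohexa-1,4-diene (a masked 2-alkylcyclohexane-1,3-dione with C14 bonded to C13), and the same dissolving metal cleaves the sulfonate S–O bond to free the C23 alcohol.

Step 15
Reactants: 24 bicyclic lactam diene alcohol
Product: 25 TBS ether
Conditions: TBSCl, imidazole, DMF, 25 °C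
Reagents that add atoms: tert-butyldimethylsilyl chloride (TBSCl), CC(C)(C)[Si](C)(C)Cl
Why: Silylation of the primary alcohol under neutral conditions, which the acid-labile bis(enol ether) tolerates.

Step 16
Reactants: 25 TBS ether; 26 methyl 2-(bromomethyl)acrylate
Product: 27 C7-allylated lactam
Conditions: LiN(iPr)2, THF, −78 °C; then 26, −78 → −40 °C
Reagents that add atoms: none
Why: Lactam enolate alkylation with the allylic bromide (SN2 and SN2′ give the same product) at C7, the only acidic site, with no need to control the new C7 centre because step 19 planarises it.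

Step 17
Reactants: 27 C7-allylated lactam
Product: 28 2-alkylcyclohexane-1,3-dione
Conditions: 0.5 M aq. HCl, THF, 0 °C
Reagents that add atoms: water, O
Why: Enol ether hydrolysis, which is far faster than hydrolysis of the dioxolane or the neopentyl silyl ether, releases the 1,3-dione.

Step 18
Reactants: 28 2-alkylcyclohexane-1,3-dione
Product: 29 vinylogous acyl triflate (key-step precursor)
Conditions: Tf2O, pyridine, CH2Cl2, −78 → 0 °C
Reagents that add atoms: trifluoromethanesulfonic anhydride (Tf2O), O=S(=O)(OS(=O)(=O)C(F)(F)F)C(F)(F)F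
Why: O-Sulfonylation of the symmetric 1,3-dione (a vinylogous acid) gives the β-triflyloxy enone, and either carbonyl leads to the same compound.

Step 19
Reactants: 29 vinylogous acyl triflate (key-step precursor)
Product: 30 tetracyclic enone
Conditions: KN(SiMe3)2 (2.4 equiv), Pd2(dba)3 (5 mol %), t-Bu3P·HBF4 (12 mol %), THF–toluene (0.01 M), −78 → 45 °C; then aq. NH4Cl
Reagents that add atoms: none
Why: The first equivalent of base turns the ring B ketone into its enolate and the second forms the C7=C8 lactam enolate, which is endocyclic to ring D only because C7 is not yet a bridgehead; zerovalent palladium adds oxidatively into the C15–OTf bond, the lactam enolate replaces triflate on palladium, and C–C reductive elimination forms C7–C15 and returns the catalyst. The closest known reaction type is the palladium-catalysed intramolecular α-alkenylation (and α-arylation) of ketone and amide enolates used to build bridged azabicycles. Ring C closes as a six-membered ring in the endo sense with respect to C14=C15 (both alkene carbons lie inside the new ring) through a seven-membered palladacycle, and protonation of the ring B enolate on work-up returns C14=C15 in conjugation with C20. The new stereocentre C7 is set by the tether alone: the C12–C13 arm can reach only the face of the ring D enolate on which it stands, so C6 is forced to the other face and either C7 epimer of 29 should give the same 3-azabicyclo[3.3.1]nonan-2-one. The step needs chemoselectivity for C7 over the more acidic C19 and C16 positions and over the acrylate; the ring B enolate is a bystander that cannot reach C15, the 2-substituted acrylate has no conjugated acidic proton, and the hindered silylamide at high dilution should hold back conjugate addition. The dioxolane at C30 and the silyl ether at C23 keep the second ketone and the primary alcohol out of the enolate chemistry.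

Step 20
Reactants: 30 tetracyclic enone
Product: 31 α-keto ester
Conditions: K2OsO4·2H2O (4 mol %), NaIO4 (4 equiv), 2,6-lutidine, dioxane–H2O (3:1), 25 °C
Reagents that add atoms: NaIO4 (oxygen delivered through the osmium catalyst), [Na+].[O-]I(=O)(=O)=O
Why: Lemieux–Johnson oxidation, in which osmium tetroxide dihydroxylates the unhindered 1,1-disubstituted acrylate alkene much faster than the tetrasubstituted enone and periodate cleaves the diol to the C5 ketone.

Step 21
Reactants: 31 α-keto ester
Product: 32 aldol adduct (ring A closed)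
Conditions: KOt-Bu (0.2 equiv), t-BuOH–THF, 0 °C
Reagents that add atoms: none
Why: Intramolecular vinylogous aldol addition, in which the thermodynamic dienolate of the enone attacks the highly electrophilic C5 ketone through γ-carbon C16 (5-exo-trig) to close ring A; the centres formed at C5 and C16 are removed again in steps 22 and 23.

Step 22
Reactants: 32 aldol adduct (ring A closed)
Product: 33 dienone ester
Conditions: SOCl2, pyridine, CH2Cl2, 0 °C
Reagents that add atoms: none
Why: Dehydration of the tertiary α-hydroxy ester through its chlorosulfite (pyridine-promoted elimination) should give the conjugated C5=C16 dienone ester, and any C5=C6 isomer gives the same trienolate in step 23.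

Step 23
Reactants: 33 dienone ester
Product: 35 C16 hydroxy enoate, via hydroperoxide 34 (not isolated)
Conditions: KOt-Bu, P(OEt)3, O2 (1 atm), THF–t-BuOH, −40 °C; then aq. NH4Cl
Reagents that add atoms: dioxygen, O=O
Why: Enolate autoxidation with in situ phosphite reduction of the hydroperoxide, in which the trienolate formed by deprotonation at C6 should take up oxygen at C16 (the position that restores both the enone and the C5=C6 enoate) on the face anti to quaternary C22 and its CH2OTBS group, that is syn to C8.

Step 24
Reactants: 35 C16 hydroxy enoate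
Product: 36 saturated hydroxy ester
Conditions: H2 (1 atm), [Ir(cod)(PCy3)(py)]PF6 (10 mol %), CH2Cl2, 25 °C
Reagents that add atoms: none
Why: Hydroxyl-directed hydrogenation, in which the C16 hydroxyl binds the cationic iridium catalyst and hydrogen is delivered to the same face of the trisubstituted C5=C6 enoate, should set C5 with H syn to OH and the ester anti while the tetrasubstituted enone stays.

Step 25
Reactants: 36 saturated hydroxy ester
Product: 37 keto diol
Conditions: 2 M aq. HCl, THF, 25 °C
Reagents that add atoms: water, O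
Why: Acid hydrolysis removes the dioxolane and the silyl ether in one operation, and the tertiary C16 alcohol should survive because a cation next to the electron-poor enone carbon C15 is disfavoured.

Step 26
Reactants: 37 keto diol
Product: 38 CNP0211170.1
Conditions: Ac2O, pyridine, DMAP (5 mol %), CH2Cl2, 0 °C
Reagents that add atoms: acetic anhydride (Ac2O), CC(=O)OC(C)=O
Why: DMAP-catalysed acetylation is selective for the primary C23 alcohol over the tertiary C16 hydroxyl.

Compound list

1 | 2,6-dimethoxybenzaldehyde | COc1cccc(OC)c1C=O | starting material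
2 | dimethyl succinate | COC(=O)CCC(=O)OC | starting material
3 | (E)-4-(2,6-dimethoxyphenyl)-3-(methoxycarbonyl)but-3-enoic acid (aryl cis to the CH2CO2H arm) | OC(=O)C/C(=C\c1c(OC)cccc1OC)C(=O)OC | intermediate
4 | (S)-4-(2,6-dimethoxyphenyl)-3-(methoxycarbonyl)butanoic acid | OC(=O)C[C@H](Cc1c(OC)cccc1OC)C(=O)OC | intermediate
5 | (S)-4-(2,6-dimethoxybenzyl)dihydrofuran-2(3H)-one (C=O is C23, α-CH2 is C22, benzyl-bearing CH is C12, OCH2 is C11) | O=C1OC[C@@H](Cc2c(OC)cccc2OC)C1 | intermediate
6 | sodium enolate of (4S)-4-(2,6-dimethoxybenzyl)-2-oxotetrahydrofuran-3-carbaldehyde (drawn as the neutral aldehyde, C22 not defined) | O=C1OC[C@@H](Cc2c(OC)cccc2OC)C1C=O | intermediate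
7 | (S)-4-(2,6-dimethoxybenzyl)-3-methylenedihydrofuran-2(3H)-one (exocyclic CH2 is C28) | O=C1OC[C@@H](Cc2c(OC)cccc2OC)C1=C | intermediate
8 | tert-butyl 4-chloro-3-oxobutanoate | CC(C)(C)OC(=O)CC(=O)CCl | starting material
9 | tert-butyl 4-chloro-2-{[(4S)-4-(2,6-dimethoxybenzyl)-2-oxotetrahydrofuran-3-yl]methyl}-3-oxobutanoate, epimers at C22 and C29 | O=C1OC[C@@H](Cc2c(OC)cccc2OC)C1CC(C(=O)OC(C)(C)C)C(=O)CCl | intermediate
10 | spiro compound: γ-lactone C23(=O)–O–C11H2–C12H(CH2Ar)–C22 sharing C22 with cyclopentanone C22–C7H2–C8(=O)–C29H(CO2t-Bu)–C28H2; C12 S, C22 S with C7 anti and C28 syn to the benzyl group, C29 epimers | O=C1OC[C@@H](Cc3c(OC)cccc3OC)[C@]12CC(=O)C(C(=O)OC(C)(C)C)C2 | intermediate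
11 | (R)-3-amino-2-methylpropanoic acid | C[C@H](CN)C(O)=O | starting material
12 | N-(9-fluorenylmethoxycarbonyloxy)succinimide (Fmoc-OSu) | O=C(OCC1c2ccccc2-c2ccccc12)ON1C(=O)CCC1=O | starting material
13 | (R)-3-{[(9H-fluoren-9-ylmethoxy)carbonyl]amino}-2-methylpropanoic acid | OC(=O)[C@H](C)CNC(=O)OCC1c2ccccc2-c2ccccc12 | intermediate
14 | acid chloride of 13, same configuration at C32 | ClC(=O)[C@H](C)CNC(=O)OCC1c2ccccc2-c2ccccc12 | intermediate
15 | 10 acylated at C29 with the C30(=O)–C32H(CH3)–C34H2–NHFmoc chain (C29 quaternary, epimers; C12, C22 as in 10; C32 as in 11) | O=C1OC[C@@H](Cc3c(OC)cccc3OC)[C@]12CC(=O)C(C(=O)OC(C)(C)C)(C(=O)[C@H](C)CNC(=O)OCC3c4ccccc4-c4ccccc34)C2 | intermediate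
16 | free primary amine from 15 (N10H2) | O=C1OC[C@@H](Cc3c(OC)cccc3OC)[C@]12CC(=O)C(C(=O)OC(C)(C)C)(C(=O)[C@H](C)CN)C2 | intermediate
17 | nine-membered lactam N10H–C8(=O)–C7H2–C22–C28H2–C29H(CO2t-Bu)–C30(=O)–C32H(CH3)–C34H2, spiro at C22 to the γ-lactone of 10; C12, C22, C32 as before, C29 epimers | O=C1OC[C@@H](Cc3c(OC)cccc3OC)[C@@]12CC(C(=O)OC(C)(C)C)C(=O)[C@H](C)CNC(=O)C2 | intermediate
18 | β-keto acid from 17 (CO2H on C29) | O=C1OC[C@@H](Cc3c(OC)cccc3OC)[C@@]12CC(C(O)=O)C(=O)[C@H](C)CNC(=O)C2 | intermediate
19 | nine-membered keto lactam (C29H2, C30 ketone) spiro to the γ-lactone; C12, C22, C32 as before | O=C1OC[C@@H](Cc3c(OC)cccc3OC)[C@@]12CCC(=O)[C@H](C)CNC(=O)C2 | intermediate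
20 | 19 with C30 as its 1,3-dioxolane | O=C1OC[C@@H](Cc3c(OC)cccc3OC)[C@@]12CCC3(OCCO3)[C@H](C)CNC(=O)C2 | intermediate
21 | nine-membered lactam ketal with C22 bearing C23H2OH and the chain C12H(CH2Ar)–C11H2OH | OC[C@@H](Cc1c(OC)cccc1OC)[C@]1(CO)CCC2(OCCO2)[C@H](C)CNC(=O)C1 | intermediate
22 | bis(4-toluenesulfonate) of 21 (C11–OTs and C23–OTs) | Cc1ccc(cc1)S(=O)(=O)OC[C@@H](Cc1c(OC)cccc1OC)[C@]1(COS(=O)(=O)c2ccc(C)cc2)CCC2(OCCO2)[C@H](C)CNC(=O)C1 | intermediate
23 | 1-azabicyclo[5.2.2]undecane lactam: ring D N10–C8(=O)–C7H2–C22–C12H–C11H2, bridged from N10 to C22 by C34H2–C32H(CH3)–C30(dioxolane)–C29H2–C28H2; C12 bears CH2Ar, C22 bears CH2OTs; C12, C22, C32 as in the target | C1C(=O)N2C[C@@H](Cc3c(OC)cccc3OC)[C@]1(COS(=O)(=O)c3ccc(C)cc3)CCC3(OCCO3)[C@H](C)C2 | intermediate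
24 | as 23 with C22–CH2OH and the aryl group reduced to 2,6-dimethoxycyclohexa-2,5-dien-1-yl (C14 sp3) | C1C(=O)N2C[C@@H](CC3C(OC)=CCC=C3OC)[C@]1(CO)CCC3(OCCO3)[C@H](C)C2 | intermediate
25 | tert-butyldimethylsilyl ether of 24 | C1C(=O)N2C[C@@H](CC3C(OC)=CCC=C3OC)[C@]1(CO[Si](C)(C)C(C)(C)C)CCC3(OCCO3)[C@H](C)C2 | intermediate
26 | methyl 2-(bromomethyl)acrylate | C=C(CBr)C(=O)OC | starting material
27 | 25 carrying CH2C(=CH2)CO2CH3 on C7 (one C7 epimer drawn, mixture used) | COC(=O)C(=C)C[C@@H]1C(=O)N2C[C@@H](CC3C(OC)=CCC=C3OC)[C@]1(CO[Si](C)(C)C(C)(C)C)CCC3(OCCO3)[C@H](C)C2 | intermediate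
28 | 27 with the dienyl group hydrolysed to 2,6-dioxocyclohexyl (2-alkylcyclohexane-1,3-dione, drawn as the diketone) | COC(=O)C(=C)C[C@@H]1C(=O)N2C[C@@H](CC3C(=O)CCCC3=O)[C@]1(CO[Si](C)(C)C(C)(C)C)CCC3(OCCO3)[C@H](C)C2 | intermediate
29 | key-step precursor: bicyclic lactam with C13 bonded to C14 of a 3-triflyloxycyclohex-2-en-1-one (C15–OTf, C20=O), C7–CH2C(=CH2)CO2CH3, C22–CH2OTBS, C30 dioxolane (one C7 epimer drawn) | COC(=O)C(=C)C[C@@H]3C(=O)N4C[C@@H](CC5=C(OS(=O)(=O)C(F)(F)F)CCCC5=O)[C@]3(CO[Si](C)(C)C(C)(C)C)CCC6(OCCO6)[C@H](C)C4 | intermediate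
30 | tetracyclic enone: C7–C15 bond closed, rings B, C, D and the nine-membered ring, C14=C15–C20=O, C7 quaternary as in the target | COC(=O)C(=C)C[C@@]23C(=O)N4C[C@@H](CC5=C2CCCC5=O)[C@]3(CO[Si](C)(C)C(C)(C)C)CCC6(OCCO6)[C@H](C)C4 | intermediate
31 | 30 with the side chain cleaved to C7–C6H2–C5(=O)–CO2CH3 | COC(=O)C(=O)C[C@@]23C(=O)N4C[C@@H](CC5=C2CCCC5=O)[C@]3(CO[Si](C)(C)C(C)(C)C)CCC6(OCCO6)[C@H](C)C4 | intermediate
32 | ring A closed by C5–C16: C5(OH)(CO2CH3), C16–H (epimers at C5 and C16) | COC(=O)C1(O)C[C@@]23C(=O)N4C[C@@H](CC5=C2C1CCC5=O)[C@]3(CO[Si](C)(C)C(C)(C)C)CCC6(OCCO6)[C@H](C)C4 | intermediate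
33 | dienone ester with C5=C16 and C14=C15 | COC(=O)C=1C[C@@]23C(=O)N4C[C@@H](CC5=C2C=1CCC5=O)[C@]3(CO[Si](C)(C)C(C)(C)C)CCC6(OCCO6)[C@H](C)C4 | intermediate
34 | C16 hydroperoxide with C5=C6 (OOH syn to C8) | COC(=O)C1=C[C@@]23C(=O)N4C[C@@H](CC5=C2[C@]1(OO)CCC5=O)[C@]3(CO[Si](C)(C)C(C)(C)C)CCC6(OCCO6)[C@H](C)C4 | intermediate
35 | C16 tertiary alcohol with C5=C6 enoate (OH syn to C8, anti to C22) | COC(=O)C1=C[C@@]23C(=O)N4C[C@@H](CC5=C2[C@]1(O)CCC5=O)[C@]3(CO[Si](C)(C)C(C)(C)C)CCC6(OCCO6)[C@H](C)C4 | intermediate
36 | 35 hydrogenated at C5=C6 (C5–H syn to C16–OH, ester anti) | COC(=O)[C@@H]1C[C@@]23C(=O)N4C[C@@H](CC5=C2[C@]1(O)CCC5=O)[C@]3(CO[Si](C)(C)C(C)(C)C)CCC6(OCCO6)[C@H](C)C4 | intermediate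
37 | 36 with free C30 ketone and free C23 alcohol | COC(=O)[C@@H]1C[C@@]23C(=O)N4C[C@@H](CC5=C2[C@]1(O)CCC5=O)[C@]3(CO)CCC(=O)[C@H](C)C4 | intermediate
38 | CNP0211170.1 (C23 acetate of 37) | COC(=O)[C@@H]1C[C@@]23C(=O)N4C[C@@H](CC5=C2[C@]1(O)CCC5=O)[C@]3(COC(C)=O)CCC(=O)[C@H](C)C4 | target

Total step count: 26. Longest linear sequence: 25 steps (steps 1–5 and 7–26, from 2,6-dimethoxybenzaldehyde).

Steps most likely to fail

Step 19. Enolisation at the hindered tertiary C7–H may be too slow beside decay of the ring B enolate and loss of the triflate by S–O cleavage, or the alkenylpalladium may be protonated instead of coupled. The fallback generates the C7 nucleophile without base. Starting from 27, LiN(iPr)2 and CBr4 (THF, −78 °C) should give the tertiary α-bromo lactam F1. Hydrolysis and triflation under the conditions of steps 17 and 18 give the bromo dione F2 and the bromo vinylogous triflate F3. Activated zinc dust (THF, 25 °C) then inserts into the C7–Br bond to form the zinc amide enolate (a Reformatsky reagent), which is coupled intramolecularly with the C15 triflate under zerovalent palladium catalysis (Pd2(dba)3, t-Bu3P, THF, 25–50 °C), a known coupling mode of amide Reformatsky reagents. The route is rejoined at 30.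

Step 23. Oxygen may be taken up at C14 or C6 of the trienolate instead of C16, or from the wrong face. The fallback replaces enolate oxygenation by a pericyclic one. Starting from 33, singlet oxygen (O2, tetraphenylporphyrin, visible light, CH2Cl2, −20 °C) in a Schenck ene reaction should abstract a C6 hydrogen, which is geminal to the ester, and bond to C16 with shift of the double bond to C5=C6. This gives hydroperoxide 34, which PPh3 reduces to 35, where the route is rejoined. No compound outside the list is made (F0).

Step 5. The dianion ring closure may show poor facial selectivity at C22 or O-alkylation of the β-keto ester enolate. The fallback builds the spiro ring by two intermolecular enolate reactions and a Dieckmann condensation. Starting from 5, LiN(iPr)2 and tert-butyl acrylate (THF, −78 °C) give the trans Michael adduct F4. A second deprotonation (LiN(iPr)2, equilibrated to the more acidic lactone enolate) and methyl bromoacetate alkylate C22 anti to the benzyl group to give the diester lactone F5. KOt-Bu (THF, 0 °C) closes C29 onto the methyl ester and returns 10.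

Further compounds

F1 | step 19 | C7-bromo derivative of 27 (tertiary α-bromo lactam, C7 not defined) | COC(=O)C(=C)CC1(Br)C(=O)N2C[C@@H](CC3C(OC)=CCC=C3OC)[C@]1(CO[Si](C)(C)C(C)(C)C)CCC3(OCCO3)[C@H](C)C2
F2 | step 19 | C7-bromo derivative of 28 (bromo dione) | COC(=O)C(=C)CC1(Br)C(=O)N2C[C@@H](CC3C(=O)CCCC3=O)[C@]1(CO[Si](C)(C)C(C)(C)C)CCC3(OCCO3)[C@H](C)C2
F3 | step 19 | C7-bromo derivative of 29 (bromo vinylogous triflate) | COC(=O)C(=C)CC1(Br)C(=O)N2C[C@@H](CC3=C(OS(=O)(=O)C(F)(F)F)CCCC3=O)[C@]1(CO[Si](C)(C)C(C)(C)C)CCC3(OCCO3)[C@H](C)C2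
F0 | step 23 | none | none
F4 | step 5 | tert-butyl 3-[(4S)-4-(2,6-dimethoxybenzyl)-2-oxotetrahydrofuran-3-yl]propanoate, 3,4-trans | O=C1OC[C@@H](Cc2c(OC)cccc2OC)[C@@H]1CCC(=O)OC(C)(C)C
F5 | step 5 | methyl 2-[(4S)-3-(3-tert-butoxy-3-oxopropyl)-4-(2,6-dimethoxybenzyl)-2-oxotetrahydrofuran-3-yl]acetate, CH2CO2CH3 anti to the benzyl group | O=C1OC[C@@H](Cc2c(OC)cccc2OC)[C@@]1(CC(=O)OC)CCC(=O)OC(C)(C)C
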